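**Retrosynthetic overview**
- Feature: ring A carries one substituent, the C7 hydroxyl, para to C4a (which holds the C4 ketone) and meta to C8a (which holds O1). A 1-methoxy-3-silyloxybutadiene writes exactly this pattern onto an acceptor-bearing olefin, so ring A can be built last.
- Key disconnection: C4a–C5 and C8–C8a, leading back to a monocyclic (S)-2-aryl-5-(phenylsulfonyl)-2,3-dihydropyran-4-one and the diene. The methoxy, silyl and sulfonyl groups leave on aromatisation, and C2 is a spectator.
- The sulfone comes from the C5–H pyranone by iodination and copper-mediated sulfinate coupling. Ring C and C2 come from a Ti(OiPr)4/BINOL hetero-Diels–Alder reaction of the ring B aldehyde with the same diene.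
- Ring B aldehyde: 3,4-dihydroxybenzaldehyde, 4-O-(1,1-dimethylpropargyl) ether, 3-O-silylation, semihydrogenation, aromatic Claisen shift from O4 to C5, O-methylation.
- Ring order: B (bought), then C (step 6), then A (step 9); desilylation ends the route.

Key step: step 9

Assumption: the (S)-BINOL/Ti(OiPr)4 catalyst is taken to direct attack to the Si face of the aryl aldehyde, as it does in its allylation and aldol reactions; if the CD curve of the final flavanone shows the opposite sense, (R)-BINOL is used and nothing else changes.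

Abbreviations:
- Ar = 3-(tert-butyldimethylsilyloxy)-4-methoxy-5-(3-methylbut-2-en-1-yl)phenyl
- prenyl = 3-methylbut-2-en-1-yl
- TBS = tert-butyldimethylsilyl
- TMS = trimethylsilyl
- Pyranone numbering (O1, C2–C6) applies up to step 8. Flavanone numbering (O1, C2–C4, C4a, C5–C8, C8a) applies from step 9.

**Step 1**
Reactants: 1 3,4-dihydroxybenzaldehyde; 2 3-chloro-3-methylbut-1-yne
Product: 3 3-hydroxy-4-[(2-methylbut-3-yn-2-yl)oxy]benzaldehyde
Conditions: 2 (1.2 equiv), DBU (1.1 equiv), CuCl2·2H2O (1 mol %), MeCN, 0 °C, under argon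
Reagents that add atoms: none
Why: Copper-catalysed propargylic O-alkylation of a phenoxide: one equivalent of base ionises only the 4-OH, the more acidic phenol because it is para to the formyl group, and this phenoxide captures the copper-bound propargyl/allenylidene electrophile formed from 2 at a temperature too low for chromene or benzodioxine formation.

**Step 2**
Reactants: 3 3-hydroxy-4-[(2-methylbut-3-yn-2-yl)oxy]benzaldehyde
Product: 4 3-(tert-butyldimethylsilyloxy)-4-[(2-methylbut-3-yn-2-yl)oxy]benzaldehyde
Conditions: TBSCl, imidazole, CH2Cl2, rt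
Reagents that add atoms: tert-butyldimethylsilyl chloride, CC(C)(C)[Si](C)(C)Cl
Why: Standard imidazole-promoted silylation of the only free phenol, which also removes the nucleophile that could add to the alkyne.

**Step 3**
Reactants: 4 3-(tert-butyldimethylsilyloxy)-4-[(2-methylbut-3-yn-2-yl)oxy]benzaldehyde
Product: 5 3-(tert-butyldimethylsilyloxy)-4-[(2-methylbut-3-en-2-yl)oxy]benzaldehyde
Conditions: H2 (1 atm), Pd/CaCO3 poisoned with Pb(OAc)2, quinoline, EtOAc, rt
Reagents that add atoms: none
Why: Lindlar-type semihydrogenation: the poisoned palladium surface reduces the terminal alkyne to the alkene and should leave the aldehyde, the aryl ether and the silyl ether alone if hydrogen uptake is stopped at one equivalent.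

**Step 4**
Reactants: 5 3-(tert-butyldimethylsilyloxy)-4-[(2-methylbut-3-en-2-yl)oxy]benzaldehyde
Product: 7 3-(tert-butyldimethylsilyloxy)-4-hydroxy-5-prenylbenzaldehyde, via ortho-dienone 6 (not isolated)
Conditions: PhNEt2, 140 °C, under argon
Reagents that add atoms: none
Why: Aromatic Claisen rearrangement: the [3,3] shift of the 1,1-dimethylallyl ether, accelerated by the gem-dimethyl group, can end productively only at C5 because the other ortho position C3 carries the silyloxy group, and tautomerisation of 6 gives the phenol with the allyl unit inverted to prenyl, while the basic solvent suppresses acid-induced chroman formation.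

**Step 5**
Reactants: 7 3-(tert-butyldimethylsilyloxy)-4-hydroxy-5-prenylbenzaldehyde
Product: 8 3-(tert-butyldimethylsilyloxy)-4-methoxy-5-prenylbenzaldehyde
Conditions: MeOH, PPh3, DIAD, THF, 0 °C → rt
Reagents that add atoms: methanol, CO
Why: Mitsunobu etherification: the single free phenol, acidic through its para formyl group, is methylated by the methoxyphosphonium salt under nearly neutral conditions, so the phenoxide is short-lived and the adjacent silyl ether should neither migrate to O4 nor be cleaved.

**Step 6**
Reactants: 8 3-(tert-butyldimethylsilyloxy)-4-methoxy-5-prenylbenzaldehyde; 9 (E)-1-methoxy-3-(trimethylsilyloxy)buta-1,3-diene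
Product: 11 (S)-2-Ar-2,3-dihydro-4H-pyran-4-one, via Mukaiyama aldol adduct 10 (not isolated)
Conditions: Ti(OiPr)4 (10 mol %), (S)-BINOL (20 mol %), 4 Å molecular sieves, Et2O, −20 °C; then TFA (0.2 equiv), CH2Cl2, 0 °C
Reagents that add atoms: none
Why: Enantioselective hetero-Diels–Alder reaction in its stepwise Mukaiyama-aldol form: the BINOLate complex of tetravalent titanium binds the aldehyde and leaves its Si face open to the CH2 terminus of 9, which sets C2 as S in 10, and TFA then closes ring C by attack of the C2 oxygen on the methoxyenone terminus with loss of methanol, a closure that does not touch the C2–O bond.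

**Step 7**
Reactants: 11 (S)-2-Ar-2,3-dihydro-4H-pyran-4-one
Product: 12 (S)-2-Ar-5-iodo-2,3-dihydro-4H-pyran-4-one
Conditions: I2 (1.5 equiv), pyridine/CH2Cl2, 0 °C → rt, dark
Reagents that add atoms: iodine, II
Why: Electrophilic alpha-iodination of an enone under the iodine–pyridine protocol: C5 is the nucleophilic carbon of the vinylogous ester, pyridine removes H-5 from the iodinated oxocarbenium ion, the prenyl alkene survives because its addition of iodine is reversible, and pyridine is too weak a base to enolise C3.

**Step 8**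
Reactants: 12 (S)-2-Ar-5-iodo-2,3-dihydro-4H-pyran-4-one
Product: 13 (S)-2-Ar-5-(phenylsulfonyl)-2,3-dihydro-4H-pyran-4-one
Conditions: anhydrous PhSO2Na (1.5 equiv), CuI (1.2 equiv), DMF, 70 °C, under argon
Reagents that add atoms: sodium benzenesulfinate, [Na+].[O-]S(=O)c1ccccc1
Why: Ullmann-type C(sp2)–S coupling of an alkenyl iodide with a sulfinate salt at monovalent copper, which delivers the S-bound sulfone without any oxidant that would attack the prenyl alkene, and which is run without amine ligand or added base so that neither attack at C6 nor E1cB opening at O1–C2 can erode C2.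

**Step 9**
Reactants: 13 (S)-2-Ar-5-(phenylsulfonyl)-2,3-dihydro-4H-pyran-4-one; 9 (E)-1-methoxy-3-(trimethylsilyloxy)buta-1,3-diene
Product: 16 (S)-3'-(tert-butyldimethylsilyloxy)-7-hydroxy-4'-methoxy-5'-prenylflavanone, via cis-fused cycloadduct 14 (not isolated), via sulfonyl enone 15 (not isolated)
Conditions: 9 (3 equiv), toluene, 100 °C, sealed tube; evaporate; TMSOTf (0.1 equiv), CH2Cl2, −78 °C; then DBU (2.5 equiv), −78 → 0 °C; AcOH quench
Reagents that add atoms: none
Why: Proposed new method: a normal-electron-demand [4+2] cycloaddition (concerted but very asynchronous, or a Mukaiyama–Michael addition followed by ring closure) joins the nucleophilic CH2 terminus of 9 to C6 of 13, the carbon beta to both the ketone and the sulfone, and the methoxy-bearing terminus to C5, so ring A is closed intermolecularly as a six-membered carbocycle through the new C8–C8a and C4a–C5 bonds. The closest known reaction type is the Diels–Alder/eliminative aromatisation of 1-alkoxy-3-silyloxydienes with alpha-sulfinyl or alpha-sulfonyl enones and with 3-acceptor-substituted chromones, whereas a 2,3-dihydropyran-4-one without a fused benzene ring has not served as the dienophile. The selectivity that matters is regiochemical, and it is secured by the matched polarisation of both partners, which places the silyloxy carbon next to C8 and hence the oxygen at C7, para to C4a, and not at C6. The order of the eliminations is imposed by the reagents: a sulfone, unlike a sulfoxide, does not leave thermally, so catalytic TMSOTf first expels the C5 methoxy group by push from the C6=C7 silyl enol ether to give 15, in which C5 is vinylic and the ring oxygen at C8a is retained, and only then does DBU remove H-8a together with the cis sulfinate at C4a, the gain in aromaticity paying for the syn geometry, after which the dienone tautomerises to the C7 phenol. The centres formed at C4a, C5 and C8a (cis fusion from suprafacial addition, with face and endo/exo outcome irrelevant) are all erased, so no new stereocentre survives. C2 takes part in no bond change, O1 is a poor alkoxide-type leaving group until ring A is aromatic, and afterwards the 7-phenoxide formed by DBU, para-conjugated with the C4 carbonyl, lowers the C3–H acidity and guards against retro-oxa-Michael racemisation.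

**Step 10**
Reactants: 16 (S)-3'-(tert-butyldimethylsilyloxy)-7-hydroxy-4'-methoxy-5'-prenylflavanone
Product: 17 erylatissin C, (S)-7,3'-dihydroxy-4'-methoxy-5'-prenylflavanone
Conditions: TBAF (1.1 equiv), AcOH (1.3 equiv), THF, 0 °C
Reagents that add atoms: none
Why: Fluoride-induced cleavage of the aryl silyl ether, with acetic acid buffering the phenoxides so that retro-oxa-Michael opening of ring C, the racemisation path of flavanones, is not triggered, and with the 4'-methoxy group ruling out a para-quinone-methide pathway.

**Compound list**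
1 | 3,4-dihydroxybenzaldehyde | O=Cc1ccc(O)c(O)c1 | starting material
2 | 3-chloro-3-methylbut-1-yne | CC(C)(Cl)C#C | starting material
3 | 3-hydroxy-4-[(2-methylbut-3-yn-2-yl)oxy]benzaldehyde | O=Cc1ccc(OC(C)(C)C#C)c(O)c1 | intermediate
4 | 3-(tert-butyldimethylsilyloxy)-4-[(2-methylbut-3-yn-2-yl)oxy]benzaldehyde | O=Cc1ccc(OC(C)(C)C#C)c(O[Si](C)(C)C(C)(C)C)c1 | intermediate
5 | 3-(tert-butyldimethylsilyloxy)-4-[(2-methylbut-3-en-2-yl)oxy]benzaldehyde | O=Cc1ccc(OC(C)(C)C=C)c(O[Si](C)(C)C(C)(C)C)c1 | intermediate
6 | 3-(tert-butyldimethylsilyloxy)-4-oxo-5-prenylcyclohexa-1,5-diene-1-carbaldehyde skeleton (ortho-dienone, C5 sp3, racemic, centre erased on tautomerisation) | O=CC1=CC(CC=C(C)C)C(=O)C(O[Si](C)(C)C(C)(C)C)=C1 | intermediate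
7 | 3-(tert-butyldimethylsilyloxy)-4-hydroxy-5-(3-methylbut-2-en-1-yl)benzaldehyde | O=Cc1cc(CC=C(C)C)c(O)c(O[Si](C)(C)C(C)(C)C)c1 | intermediate
8 | 3-(tert-butyldimethylsilyloxy)-4-methoxy-5-(3-methylbut-2-en-1-yl)benzaldehyde | COc1c(O[Si](C)(C)C(C)(C)C)cc(C=O)cc1CC=C(C)C | intermediate
9 | (E)-1-methoxy-3-(trimethylsilyloxy)buta-1,3-diene | CO/C=C/C(=C)O[Si](C)(C)C | starting material
10 | (S,E)-5-[3-(tert-butyldimethylsilyloxy)-4-methoxy-5-prenylphenyl]-1-methoxy-5-(trimethylsilyloxy)pent-1-en-3-one | COc1c(O[Si](C)(C)C(C)(C)C)cc([C@@H](O[Si](C)(C)C)CC(=O)/C=C/OC)cc1CC=C(C)C | intermediate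
11 | (S)-2-[3-(tert-butyldimethylsilyloxy)-4-methoxy-5-prenylphenyl]-2,3-dihydro-4H-pyran-4-one | COc1c(O[Si](C)(C)C(C)(C)C)cc([C@@H]2CC(=O)C=CO2)cc1CC=C(C)C | intermediate
12 | (S)-2-[3-(tert-butyldimethylsilyloxy)-4-methoxy-5-prenylphenyl]-5-iodo-2,3-dihydro-4H-pyran-4-one | COc1c(O[Si](C)(C)C(C)(C)C)cc([C@@H]2CC(=O)C(I)=CO2)cc1CC=C(C)C | intermediate
13 | (S)-2-[3-(tert-butyldimethylsilyloxy)-4-methoxy-5-prenylphenyl]-5-(phenylsulfonyl)-2,3-dihydro-4H-pyran-4-one | COc1c(O[Si](C)(C)C(C)(C)C)cc([C@@H]2CC(=O)C(S(=O)(=O)c3ccccc3)=CO2)cc1CC=C(C)C | intermediate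
14 | (2S)-2-Ar-5-methoxy-4a-(phenylsulfonyl)-7-(trimethylsilyloxy)-2,3,4a,5,8,8a-hexahydro-4H-chromen-4-one (cis-fused, diastereomer mixture at C4a/C5/C8a, all three erased later) | COc1c(O[Si](C)(C)C(C)(C)C)cc([C@@H]2CC(=O)C3(S(=O)(=O)c4ccccc4)C(OC)C=C(O[Si](C)(C)C)CC3O2)cc1CC=C(C)C | intermediate
15 | (2S)-2-Ar-4a-(phenylsulfonyl)-2,3,8,8a-tetrahydro-4H-chromene-4,7(4aH)-dione (cis-fused, C4a/C8a erased later) | COc1c(O[Si](C)(C)C(C)(C)C)cc([C@@H]2CC(=O)C3(S(=O)(=O)c4ccccc4)C=CC(=O)CC3O2)cc1CC=C(C)C | intermediate
16 | (S)-3'-(tert-butyldimethylsilyloxy)-7-hydroxy-4'-methoxy-5'-prenylflavanone | COc1c(O[Si](C)(C)C(C)(C)C)cc([C@@H]2CC(=O)c3ccc(O)cc3O2)cc1CC=C(C)C | intermediate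
17 | erylatissin C, (S)-7,3'-dihydroxy-4'-methoxy-5'-prenylflavanone | COc1c(O)cc([C@@H]2CC(=O)c3ccc(O)cc3O2)cc1CC=C(C)C | target

**Step count**
- Total: 10 steps.
- Longest linear sequence: 10 steps (1 → 17). Diene 9 is bought and used twice.

**Steps most likely to fail**

1. **Step 9** (the step that goes beyond known chemistry).
   - What may go wrong:
     - The ring oxygen feeds electron density into C6, so cycloaddition may be too slow at temperatures at which the pyranone begins to open reversibly at O1–C2, with loss of enantiopurity.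
     - After cycloaddition, the base may cleave the C8a–O1 bond faster than it removes H-8a, which would stall aromatisation.
   - Fallback (known chemistry, sets out from 8, returns at 17): ring A is brought in ready-made and ring C is closed by an organocatalytic oxa-Michael reaction.
     - Methyl 2,4-dihydroxybenzoate is silylated at the non-chelated 4-OH (TBSCl, imidazole) to methyl 4-(tert-butyldimethylsilyloxy)-2-hydroxybenzoate F1.
     - Crossed Claisen condensation with excess LiCH2CO2tBu (THF, −78 → 0 °C) gives tert-butyl 3-[4-(tert-butyldimethylsilyloxy)-2-hydroxyphenyl]-3-oxopropanoate F2.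
     - Knoevenagel condensation of F2 with 8 (piperidine, AcOH, 4 Å molecular sieves, toluene) gives the alkylidene beta-keto ester F3.
     - The cinchona-alkaloid thiourea of the pseudoenantiomeric series that leads to S products (toluene, −25 °C) closes ring C to the tert-butyl (2S)-flavanone-3-carboxylate F4.
     - TsOH in toluene at 80 °C removes the ester group to give (S)-7,3'-bis(tert-butyldimethylsilyloxy)-4'-methoxy-5'-prenylflavanone F5.
     - The conditions of step 10, with a doubled amount of buffered fluoride, then give 17.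

2. **Step 8.**
   - What may go wrong: conjugate attack of sulfinate at C6 with ring opening, protodeiodination, cleavage of the aryl silyl ether in warm DMF, or slow coupling that forces temperatures at which C2 is eroded.
   - Fallback (sets out from 8, returns at 13): the sulfone is brought in as a carbon nucleophile and the pyranone is closed around it, so no C–I bond and no copper are needed.
     - Ti(OiPr)4/(S)-BINOL-catalysed Mukaiyama acetate aldol addition of 1-(tert-butylthio)-1-(trimethylsilyloxy)ethene to 8 (Et2O, −20 °C, then dilute HCl) gives S-tert-butyl (S)-3-Ar-3-hydroxypropanethioate F6.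
     - Excess LiCH2SO2Ph (THF, −78 °C) displaces the thiolate to give (S)-4-Ar-4-hydroxy-1-(phenylsulfonyl)butan-2-one F7.
     - N,N-dimethylformamide dimethyl acetal (toluene, rt) condenses at the active methylene to the enaminone F8.
     - On addition of BF3·OEt2 the hydroxyl of F8 displaces the amine and closes 13.

3. **Step 1.**
   - What may go wrong: incomplete discrimination between the two phenols, sluggish substitution at the tertiary centre with elimination of the chloride to the enyne, or cyclisation of the free 3-OH onto the alkyne.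
   - Fallback (sets out from 1, returns at 8): the prenyl group is attached by cross-coupling instead of a sigmatropic shift.
     - Bromination of 1 (Br2, AcOH, rt), directed ortho to the 4-OH and meta to the formyl group, gives 3-bromo-4,5-dihydroxybenzaldehyde F9.
     - Selective methylation of the more acidic para phenol (MeI, Li2CO3, DMF, 40 °C) gives 3-bromo-5-hydroxy-4-methoxybenzaldehyde F10.
     - Silylation (TBSCl, imidazole) gives 3-bromo-5-(tert-butyldimethylsilyloxy)-4-methoxybenzaldehyde F11.
     - Stille coupling with tributyl(3-methylbut-2-en-1-yl)stannane (Pd(PPh3)4, toluene, 110 °C) gives 8.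

**Further compounds**
F1 | step 9 | methyl 4-(tert-butyldimethylsilyloxy)-2-hydroxybenzoate | COC(=O)c1ccc(O[Si](C)(C)C(C)(C)C)cc1O
F2 | step 9 | tert-butyl 3-[4-(tert-butyldimethylsilyloxy)-2-hydroxyphenyl]-3-oxopropanoate | CC(C)(C)OC(=O)CC(=O)c1ccc(O[Si](C)(C)C(C)(C)C)cc1O
F3 | step 9 | tert-butyl 3-Ar-2-[4-(tert-butyldimethylsilyloxy)-2-hydroxybenzoyl]prop-2-enoate (alkylidene beta-keto ester, alkene geometry not defined) | COc1c(O[Si](C)(C)C(C)(C)C)cc(C=C(C(=O)OC(C)(C)C)C(=O)c2ccc(O[Si](C)(C)C(C)(C)C)cc2O)cc1CC=C(C)C
F4 | step 9 | tert-butyl (2S)-2-Ar-7-(tert-butyldimethylsilyloxy)-4-oxochromane-3-carboxylate (C3 epimerisable) | COc1c(O[Si](C)(C)C(C)(C)C)cc([C@@H]2C(C(=O)OC(C)(C)C)C(=O)c3ccc(O[Si](C)(C)C(C)(C)C)cc3O2)cc1CC=C(C)C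
F5 | step 9 | (S)-7,3'-bis(tert-butyldimethylsilyloxy)-4'-methoxy-5'-prenylflavanone | COc1c(O[Si](C)(C)C(C)(C)C)cc([C@@H]2CC(=O)c3ccc(O[Si](C)(C)C(C)(C)C)cc3O2)cc1CC=C(C)C
F6 | step 8 | S-tert-butyl (S)-3-Ar-3-hydroxypropanethioate | COc1c(O[Si](C)(C)C(C)(C)C)cc([C@@H](O)CC(=O)SC(C)(C)C)cc1CC=C(C)C
F7 | step 8 | (S)-4-Ar-4-hydroxy-1-(phenylsulfonyl)butan-2-one | COc1c(O[Si](C)(C)C(C)(C)C)cc([C@@H](O)CC(=O)CS(=O)(=O)c2ccccc2)cc1CC=C(C)C
F8 | step 8 | (S)-5-Ar-1-(dimethylamino)-5-hydroxy-2-(phenylsulfonyl)pent-1-en-3-one (enaminone, alkene geometry not defined) | COc1c(O[Si](C)(C)C(C)(C)C)cc([C@@H](O)CC(=O)C(=CN(C)C)S(=O)(=O)c2ccccc2)cc1CC=C(C)C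
F9 | step 1 | 3-bromo-4,5-dihydroxybenzaldehyde | O=Cc1cc(O)c(O)c(Br)c1
F10 | step 1 | 3-bromo-5-hydroxy-4-methoxybenzaldehyde | COc1c(O)cc(C=O)cc1Br
F11 | step 1 | 3-bromo-5-(tert-butyldimethylsilyloxy)-4-methoxybenzaldehyde | COc1c(O[Si](C)(C)C(C)(C)C)cc(C=O)cc1Br
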